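**Retrosynthetic overview**

1. The guanine is built last: its imidazole ring is closed between a ring A salicylaldehyde and 2,5,6-triaminopyrimidin-4(3H)-one, the formyl group having been placed ortho to the ring A phenol of an N1,N4-di-Boc piperazine cyclophane.
2. The (2S,5S)-piperazine comes from borane reduction of a diaryl-ether-bridged diketopiperazine, whose N4–C3 amide is closed by the C5 amine on an activated C3 amide.
3. The strategy rests on this feature: piperazine N1, C2, C3 and C6 are the amine nitrogen, aldehyde carbon, isocyanide carbon and carboxyl carbon of an Ugi reaction. C2 carries the ring B benzyl arm (an arylacetaldehyde) and C5/N4 carry the ring A arm (an N-Boc-L-tyrosine). The tethered aldehyde–acid 9, benzylamine and 2-bromo-6-isocyanopyridine therefore close the 14-membered lactam through a 15-membered imidate and a Mumm ring contraction.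
4. Aldehyde–acid 9 comes from 3-iodo-L-tyrosine (source of C5) and tyrosol by a Chan–Lam diaryl ether coupling.
5. Ring order: 14-membered cyclophane lactam (step 8), diketopiperazine (step 9), imidazole ring of the purine (step 13). N1 carries plain benzyl so that the tertiary amide survives TFA and the N-benzyl and O-benzyl groups leave together by hydrogenolysis.

Key step: step 8

Remark: piperazine atoms are numbered N1, C2 (ring B arm), C3, N4, C5 (ring A arm), C6 throughout; 2,5,6-triaminopyrimidin-4(3H)-one is used as its commercial sulfate, and the purine is written as the 7H tautomer of the given structure.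

**Route**

Step 1
Reactants: 1 3-iodo-L-tyrosine
Product: 2 N-Boc-3-iodo-L-tyrosine
Conditions: Boc2O (1.1 equiv), NaHCO3, dioxane/H2O, 0 °C to rt; then cold 1 M HCl to pH 3
Reagents that add atoms: di-tert-butyl dicarbonate CC(C)(C)OC(=O)OC(=O)OC(C)(C)C
Why: Carbamate protection of an α-amino acid (N-acylation with Boc2O under Schotten–Baumann-type conditions), in which the amine outcompetes the phenol for the anhydride and the stereocentre is not touched.

Step 2
Reactants: 2 N-Boc-3-iodo-L-tyrosine
Product: 3 benzyl N-Boc-O-benzyl-3-iodo-L-tyrosinate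
Conditions: BnBr (2.3 equiv), K2CO3, DMF, rt
Reagents that add atoms: benzyl bromide BrCc1ccccc1
Why: Williamson etherification of the phenoxide and SN2 O-alkylation of the carboxylate run in one pot, and a carbamate-protected amino ester should not racemise under carbonate at room temperature.

Step 3
Reactants: 3 benzyl N-Boc-O-benzyl-3-iodo-L-tyrosinate
Product: 4 benzyl N-Boc-O-benzyl-3-(pinacolatoboryl)-L-tyrosinate
Conditions: B2pin2, PdCl2(dppf) (5 mol %), KOAc, DMSO, 80 °C
Reagents that add atoms: bis(pinacolato)diboron CC1(C)OB(OC1(C)C)B1OC(C)(C)C(C)(C)O1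
Why: Miyaura borylation of an aryl iodide, for which the weak base KOAc avoids both Suzuki homocoupling and epimerisation of the ester.

Step 4
Reactants: 4 benzyl N-Boc-O-benzyl-3-(pinacolatoboryl)-L-tyrosinate
Product: 5 benzyl N-Boc-O-benzyl-3-borono-L-tyrosinate
Conditions: NaIO4, NH4OAc, acetone/H2O, rt
Reagents that add atoms: water O
Why: Periodate glycol cleavage of the pinacol released in the hydrolysis equilibrium drives the boronic ester to the free boronic acid, the more reactive partner for the following Chan–Lam coupling.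

Step 5
Reactants: 5 benzyl N-Boc-O-benzyl-3-borono-L-tyrosinate; 6 tyrosol
Product: 7 benzyl N-Boc-O-benzyl-3-[4-(2-hydroxyethyl)phenoxy]-L-tyrosinate
Conditions: Cu(OAc)2, pyridine, 4 Å MS, O2 (1 atm), CH2Cl2, rt; 6 in excess (2.5 equiv)
Reagents that add atoms: none
Why: Chan–Lam–Evans O-arylation, in which the phenol of tyrosol binds divalent copper and is arylated at room temperature while the far less acidic primary alcohol is not, and the mild conditions leave the α-stereocentre intact.

Step 6
Reactants: 7 benzyl N-Boc-O-benzyl-3-[4-(2-hydroxyethyl)phenoxy]-L-tyrosinate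
Product: 8 N-Boc-O-benzyl-3-[4-(2-hydroxyethyl)phenoxy]-L-tyrosine
Conditions: LiOH, THF/H2O, 0 °C; then cold 1 M HCl to pH 3
Reagents that add atoms: lithium hydroxide [Li+].[OH-]
Why: Ester saponification at 0 °C cleaves the benzyl ester without touching the carbamate or the ethers and with little risk of epimerising an N-Boc amino acid.

Step 7
Reactants: 8 N-Boc-O-benzyl-3-[4-(2-hydroxyethyl)phenoxy]-L-tyrosine
Product: 9 N-Boc-O-benzyl-3-[4-(2-oxoethyl)phenoxy]-L-tyrosine (aldehyde–acid)
Conditions: Dess–Martin periodinane (1.2 equiv), CH2Cl2, 0 °C to rt; used crude at once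
Reagents that add atoms: none
Why: Dess–Martin oxidation converts the primary alcohol into the arylacetaldehyde under near-neutral conditions that tolerate the free carboxylic acid and avoid the base that would enolise the product.

Step 8
Reactants: 9 aldehyde–acid; 10 benzylamine; 11 2-bromo-6-isocyanopyridine
Product: 15 14-membered Ugi lactam (2S,5S; N1-benzyl; C2 carboxamide of 6-bromopyridin-2-amine; C5 NHBoc; ring A O-benzyl), via imino acid 12 (not isolated), via nitrilium carboxylate 13 (not isolated), via 15-membered O-acyl imidate 14 (not isolated)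
Conditions: 10 (1.0 equiv), 3 Å MS, CF3CH2OH, rt, 1 h; then slow addition to 11 (3 equiv) in CF3CH2OH/CH2Cl2 (final 2 mM), 40 °C, 48 h
Reagents that add atoms: none
Why: Proposed new method: benzylamine and the arylacetaldehyde of 9 give the iminium carboxylate 12, the isocyanide carbon adds to the iminium carbon (C2–C3) to give nitrilium 13, the tethered carboxylate captures the nitrilium carbon in a 15-exo-dig closure to the O-acyl imidate 14, and a Mumm O-to-N acyl shift through a five-membered tetrahedral intermediate (5-exo-trig attack of N1 on C6) forms N1–C6 and contracts the ring by one atom to the 14-membered lactam 15. The closest known reaction type is the Ugi four-centre three-component reaction of oxo acids, including macrocyclising versions with bifunctional acid–carbonyl substrates, run with a convertible 2-isocyanopyridine; it has not been shown for a meta,para-cyclophane lactam as strained as this cycloisodityrosine-type ring. The case for it is that the difficult amide bond is not made by end-to-end macrolactamisation: the ring is first closed at the larger and more flexible imidate by collapse of an ion pair, and the amide then forms by an intramolecular, strongly exergonic acyl transfer. C5 is carried unchanged from L-tyrosine, whereas C2 is created in the isocyanide addition and is fixed either there, on the ion-paired iminium carboxylate, or, if that addition is reversible, in the ring-forming capture and Mumm steps; in both cases the only controlling element is the C5 centre acting through the cyclophane, so the (2S) selectivity is not assured and the (2R) epimer is to be removed by chromatography (it cannot pass step 9 in any case). The step also needs intramolecular rather than intermolecular capture of the nitrilium ion, which the tether together with a pre-formed imine, high dilution, excess isocyanide and the weakly nucleophilic solvent should secure.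

Step 9
Reactants: 15 14-membered Ugi lactam
Product: 17 bridged (2S,5S)-N1-benzyl diketopiperazine (C3 and C6 carbonyls; ring A O-benzyl), via C5 amine 16 (not isolated)
Conditions: TFA/CH2Cl2 (1:4), 0 °C to rt; evaporate; then N-methylmorpholine, AcOH, toluene/2-butanol, 100 °C
Reagents that add atoms: none
Why: Ugi/deprotect/cyclise sequence in which acidolysis frees N4 and, on buffering and heating, the amine attacks the activated N-(6-bromopyridin-2-yl) amide at C3 in a 6-exo-trig aminolysis that only the cis (2S,5S) lactam can undergo, the N1-benzyl tertiary amide being able to adopt the cis geometry that the diketopiperazine requires.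

Step 10
Reactants: 17 bridged N1-benzyl diketopiperazine
Product: 18 (2S,5S)-N1-benzylpiperazine cyclophane, ring A O-benzyl
Conditions: BH3·THF (excess), THF, reflux; then MeOH, reflux
Reagents that add atoms: none
Why: Borane reduction of amides to amines should reduce both the tertiary and the secondary lactam without affecting the benzyl ether, the diaryl ether or the two stereocentres.

Step 11
Reactants: 18 N1-benzylpiperazine O-benzyl ether
Product: 20 (2S,5S)-N1,N4-di-Boc piperazine cyclophane with free ring A phenol, via amino phenol 19 (not isolated)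
Conditions: H2 (1 atm), Pd(OH)2/C, MeOH/AcOH, rt; filter, evaporate; then Boc2O (2.2 equiv), Et3N, CH2Cl2/MeOH, rt
Reagents that add atoms: di-tert-butyl dicarbonate CC(C)(C)OC(=O)OC(=O)OC(C)(C)C
Why: Catalytic hydrogenolysis cleaves the O-benzyl and N-benzyl groups in one operation, and carbamoylation with Boc2O then takes the two secondary amines, which are far more nucleophilic than the hindered phenol.

Step 12
Reactants: 20 N1,N4-di-Boc phenol
Product: 21 N1,N4-di-Boc ring A salicylaldehyde (CHO ortho to OH)
Conditions: MgCl2 (anhydrous), Et3N, paraformaldehyde, MeCN, reflux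
Reagents that add atoms: formaldehyde (as paraformaldehyde) C=O
Why: Magnesium-mediated ortho-formylation of phenols (Casnati–Skattebøl reaction) delivers formaldehyde from the magnesium phenoxide to the only free ortho carbon, the other ortho position bearing the aryloxy group and the para position the benzylic carbon, under conditions that keep the Boc groups.

Step 13
Reactants: 21 di-Boc salicylaldehyde; 22 2,5,6-triaminopyrimidin-4(3H)-one
Product: 25 N1,N4-di-Boc guanipiperazine A, via Schiff base 23 (not isolated), via dihydropurine 24 (not isolated)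
Conditions: 22 (as sulfate, 1.2 equiv), NaOAc, DMSO, 60 °C, N2; then O2 (1 atm), 100 °C
Reagents that add atoms: none
Why: Traube-type purine synthesis in its aldehyde version, in which the most nucleophilic 5-amino group forms the Schiff base, the 6-amino group adds to it to give the 7,8-dihydropurine, and aerobic dehydrogenation driven by aromatisation gives the 8-arylguanine.

Step 14
Reactants: 25 N1,N4-di-Boc guanipiperazine A
Product: 26 guanipiperazine A
Conditions: TFA/CH2Cl2 (1:1), anisole, 0 °C to rt; free base by ion exchange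
Reagents that add atoms: none
Why: Acidolysis of the two tert-butyl carbamates (loss of the tert-butyl cation, then decarboxylation) frees N1 and N4, with anisole present so that the electron-rich phenol is not alkylated and with no stereocentre involved.

**Compound list**

1 | 3-iodo-L-tyrosine | N[C@@H](Cc1ccc(O)c(I)c1)C(=O)O | starting material
2 | N-Boc-3-iodo-L-tyrosine | CC(C)(C)OC(=O)N[C@@H](Cc1ccc(O)c(I)c1)C(=O)O | intermediate
3 | benzyl N-Boc-O-benzyl-3-iodo-L-tyrosinate | CC(C)(C)OC(=O)N[C@@H](Cc1ccc(OCc2ccccc2)c(I)c1)C(=O)OCc1ccccc1 | intermediate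
4 | benzyl N-Boc-O-benzyl-3-(pinacolatoboryl)-L-tyrosinate | CC(C)(C)OC(=O)N[C@@H](Cc1ccc(OCc2ccccc2)c(c1)B1OC(C)(C)C(C)(C)O1)C(=O)OCc1ccccc1 | intermediate
5 | benzyl N-Boc-O-benzyl-3-borono-L-tyrosinate | CC(C)(C)OC(=O)N[C@@H](Cc1ccc(OCc2ccccc2)c(c1)B(O)O)C(=O)OCc1ccccc1 | intermediate
6 | tyrosol | OCCc1ccc(O)cc1 | starting material
7 | benzyl N-Boc-O-benzyl-3-[4-(2-hydroxyethyl)phenoxy]-L-tyrosinate | CC(C)(C)OC(=O)N[C@@H](Cc1ccc(OCc2ccccc2)c(c1)Oc1ccc(CCO)cc1)C(=O)OCc1ccccc1 | intermediate
8 | N-Boc-O-benzyl-3-[4-(2-hydroxyethyl)phenoxy]-L-tyrosine | CC(C)(C)OC(=O)N[C@@H](Cc1ccc(OCc2ccccc2)c(c1)Oc1ccc(CCO)cc1)C(=O)O | intermediate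
9 | N-Boc-O-benzyl-3-[4-(2-oxoethyl)phenoxy]-L-tyrosine (aldehyde–acid) | CC(C)(C)OC(=O)N[C@@H](Cc1ccc(OCc2ccccc2)c(c1)Oc1ccc(CC=O)cc1)C(=O)O | intermediate
10 | benzylamine | NCc1ccccc1 | starting material
11 | 2-bromo-6-isocyanopyridine | [C-]#[N+]c1cccc(Br)n1 | starting material
12 | N-benzyl imine of 9 (iminium carboxylate in solution; not isolated) | CC(C)(C)OC(=O)N[C@@H](Cc1ccc(OCc2ccccc2)c(c1)Oc1ccc(CC=NCc2ccccc2)cc1)C(=O)O | intermediate
13 | nitrilium carboxylate, (2S) epimer shown (not isolated) | CC(C)(C)OC(=O)N[C@@H](Cc1ccc(OCc2ccccc2)c(c1)Oc1ccc(C[C@H](NCc2ccccc2)C#[N+]c2cccc(Br)n2)cc1)C([O-])=O | intermediate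
14 | 15-membered cyclic O-acyl imidate (not isolated) | O=C1OC(=Nc2cccc(Br)n2)[C@@H](NCc2ccccc2)Cc2ccc(cc2)Oc2cc(ccc2OCc2ccccc2)C[C@@H]1NC(=O)OC(C)(C)C | intermediate
15 | 14-membered Ugi lactam, (2S,5S), N1-benzyl, C2 N-(6-bromopyridin-2-yl)carboxamide, C5 NHBoc, ring A O-benzyl | O=C1N(Cc2ccccc2)[C@H](C(=O)Nc2cccc(Br)n2)Cc2ccc(cc2)Oc2cc(ccc2OCc2ccccc2)C[C@@H]1NC(=O)OC(C)(C)C | intermediate
16 | C5 free amine of lactam 15 (not isolated) | O=C1N(Cc2ccccc2)[C@H](C(=O)Nc2cccc(Br)n2)Cc2ccc(cc2)Oc2cc(ccc2OCc2ccccc2)C[C@@H]1N | intermediate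
17 | bridged (2S,5S)-N1-benzyl diketopiperazine, ring A O-benzyl | c1cc2cc(c1OCc1ccccc1)Oc1ccc(cc1)C[C@H]1C(=O)N[C@H](C(=O)N1Cc1ccccc1)C2 | intermediate
18 | (2S,5S)-N1-benzylpiperazine cyclophane, ring A O-benzyl | c1cc2cc(c1OCc1ccccc1)Oc1ccc(cc1)C[C@H]1CN[C@H](CN1Cc1ccccc1)C2 | intermediate
19 | (2S,5S)-piperazine cyclophane with free phenol and free N1-H and N4-H (not isolated) | c1cc2cc(c1O)Oc1ccc(cc1)C[C@H]1CN[C@H](CN1)C2 | intermediate
20 | N1,N4-di-Boc piperazine cyclophane, free ring A phenol | c1cc2cc(c1O)Oc1ccc(cc1)C[C@H]1CN(C(=O)OC(C)(C)C)[C@H](CN1C(=O)OC(C)(C)C)C2 | intermediate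
21 | N1,N4-di-Boc ring A salicylaldehyde | O=Cc1cc2cc(c1O)Oc1ccc(cc1)C[C@H]1CN(C(=O)OC(C)(C)C)[C@H](CN1C(=O)OC(C)(C)C)C2 | intermediate
22 | 2,5,6-triaminopyrimidin-4(3H)-one | Nc1nc(N)c(N)c(=O)[nH]1 | starting material
23 | Schiff base of 21 at the 5-amino group of 22 (not isolated) | Nc1nc(N)c(N=Cc2cc3cc(c2O)Oc2ccc(cc2)C[C@H]2CN(C(=O)OC(C)(C)C)[C@H](CN2C(=O)OC(C)(C)C)C3)c(=O)[nH]1 | intermediate
24 | 8-aryl-7,8-dihydroguanine, C8 unassigned (not isolated) | Nc1nc2NC(c3cc4cc(c3O)Oc3ccc(cc3)C[C@H]3CN(C(=O)OC(C)(C)C)[C@H](CN3C(=O)OC(C)(C)C)C4)Nc2c(=O)[nH]1 | intermediate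
25 | N1,N4-di-Boc guanipiperazine A | Nc1nc2nc(-c3cc4cc(c3O)Oc3ccc(cc3)C[C@H]3CN(C(=O)OC(C)(C)C)[C@H](CN3C(=O)OC(C)(C)C)C4)[nH]c2c(=O)[nH]1 | intermediate
26 | guanipiperazine A | Nc1nc2nc(-c3cc4cc(c3O)Oc3ccc(cc3)C[C@H]3CN[C@H](CN3)C4)[nH]c2c(=O)[nH]1 | target

**Step count and risk**

Total step count: 14. Longest linear sequence: 14 steps (1 to 26); tyrosol, benzylamine, the isocyanide and the triaminopyrimidinone enter as purchased components.

Steps most likely to fail:

1. Step 8 (carries the label "Proposed new method:"). The nitrilium ion may be captured intermolecularly and give oligomers, the ring may not close or may stall before the Mumm shift because of cyclophane strain, or the isocyanide addition may show poor facial selectivity at C2. The fallback uncouples the Ugi reaction from the ring closure and closes the ring at the diaryl ether, which is known chemistry for cycloisodityrosine-type rings. It sets out from boronic acid 5. LiOH in THF/H2O cleaves the benzyl ester to N-Boc-O-benzyl-3-borono-L-tyrosine F1. An ordinary intermolecular Ugi reaction of F1 with purchased 4-hydroxyphenylacetaldehyde, benzylamine 10 and isocyanide 11 in methanol gives the open-chain Ugi adduct F2 as a mixture of C2 epimers. Copper-mediated intramolecular phenol–arylboronic acid coupling (Cu(OAc)2, pyridine, 4 Å MS, O2, CH2Cl2, high dilution) then forms the diaryl ether and the 14-membered ring, and after separation of the C2 epimers the route is rejoined at lactam 15.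

2. Step 9. The ring closure may fail because the 14-membered lactam cannot reach the cis-amide boat geometry needed for a bicycle with two planar amides, or C2 may epimerise under the buffered heating before the amine attacks. The fallback makes N4–C3 by alkylation at the alcohol oxidation level, which gives a more flexible monoketopiperazine. It sets out from lactam 15. NaOMe in MeOH at 0 °C exchanges the bromopyridyl amide for the methyl ester F3. LiBH4 in THF reduces the ester, but not the tertiary lactam or the carbamate, to the primary alcohol F4, and MsCl/Et3N gives the mesylate F5. TFA removes the Boc group to give the amino mesylate F6 as its salt, and i-Pr2NEt in MeCN at 60 °C closes the N1-benzyl piperazin-6-one F7 by 6-exo-tet N-alkylation. The BH3·THF conditions of step 10 reduce the one remaining lactam, and the route is rejoined at N1-benzylpiperazine 18.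

3. Step 13. The dehydrogenation of the dihydropurine may remain incomplete, or the electron-rich phenol and the air-sensitive triaminopyrimidinone may be degraded oxidatively before ring closure. The fallback brings the C8 carbon in at the acid oxidation level and closes the imidazole ring by dehydration instead of oxidation. It sets out from salicylaldehyde 21. Pinnick oxidation (NaClO2, NaH2PO4, 2-methyl-2-butene, t-BuOH/H2O) gives the salicylic acid F8. EDC/HOBt coupling with 22 in DMF acylates the 5-amino group to give the 5-amide F9. Base-mediated cyclodehydration (1 M NaOH, EtOH, reflux), which the Boc groups tolerate, closes the purine, and the route is rejoined at di-Boc guanine 25.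

**Further compounds**

F1 | step 8 | N-Boc-O-benzyl-3-borono-L-tyrosine | CC(C)(C)OC(=O)N[C@@H](Cc1ccc(OCc2ccccc2)c(c1)B(O)O)C(=O)O
F2 | step 8 | open-chain Ugi adduct, C2 epimers (boronic acid on ring A, free phenol on ring B) | CC(C)(C)OC(=O)N[C@@H](Cc1ccc(OCc2ccccc2)c(c1)B(O)O)C(=O)N(Cc1ccccc1)C(Cc1ccc(O)cc1)C(=O)Nc1cccc(Br)n1
F3 | step 9 | 14-membered lactam C2 methyl ester | O=C1N(Cc2ccccc2)[C@H](C(=O)OC)Cc2ccc(cc2)Oc2cc(ccc2OCc2ccccc2)C[C@@H]1NC(=O)OC(C)(C)C
F4 | step 9 | 14-membered lactam C2 hydroxymethyl compound | O=C1N(Cc2ccccc2)[C@H](CO)Cc2ccc(cc2)Oc2cc(ccc2OCc2ccccc2)C[C@@H]1NC(=O)OC(C)(C)C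
F5 | step 9 | mesylate of F4 | O=C1N(Cc2ccccc2)[C@H](COS(C)(=O)=O)Cc2ccc(cc2)Oc2cc(ccc2OCc2ccccc2)C[C@@H]1NC(=O)OC(C)(C)C
F6 | step 9 | amino mesylate (C5 free amine) | O=C1N(Cc2ccccc2)[C@H](COS(C)(=O)=O)Cc2ccc(cc2)Oc2cc(ccc2OCc2ccccc2)C[C@@H]1N
F7 | step 9 | bridged (2S,5S)-N1-benzyl piperazin-6-one, ring A O-benzyl | c1cc2cc(c1OCc1ccccc1)Oc1ccc(cc1)C[C@H]1CN[C@H](C(=O)N1Cc1ccccc1)C2
F8 | step 13 | N1,N4-di-Boc ring A salicylic acid | OC(=O)c1cc2cc(c1O)Oc1ccc(cc1)C[C@H]1CN(C(=O)OC(C)(C)C)[C@H](CN1C(=O)OC(C)(C)C)C2
F9 | step 13 | 5-(aroylamino)-2,6-diaminopyrimidin-4(3H)-one from F8 and 22 | Nc1nc(N)c(NC(=O)c2cc3cc(c2O)Oc2ccc(cc2)C[C@H]2CN(C(=O)OC(C)(C)C)[C@H](CN2C(=O)OC(C)(C)C)C3)c(=O)[nH]1
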